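## Retrosynthetic overview

1. Target ⇐ tigloylation of O8, then chloride opening of the 11,13-epoxide made from the α-methylene lactone; both come after all three rings exist.
2. Furanone ring (formed last) ⇐ transannular attack of the C10 hydroxyl on C3 of a ten-membered 1-oxo-2-yne, i.e. closure at the 1,3-dione oxidation level.
3. Ten-membered carbocycle and γ-lactone (first and second, one operation) ⇐ C6–C7 closure by intramolecular allylchromium addition to the C6 aldehyde, then O6→C12 lactonisation.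
4. Open chain ⇐ C1–C2 union of an alkynyl Grignard (C2–C6, Marshall propargylation) with a 2-C-methyl-L-ribofuranose lactol (C7–C10 and C1; from metathesis and dihydroxylation); C11–C13 by Baylis–Hillman reaction.
5. Ring order: carbocycle → lactone → furanone.

Assumption: germacrane numbering is used for all intermediates (C1–C10 ring carbons, C11–C13 lactone carbons, C14/C15 the methyls on C10/C4); TES = triethylsilyl, TBS = tert-butyldimethylsilyl; C1 and C7 epimer mixtures are carried where those centres are later destroyed.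

## Route

Step 1
Reactants: 1 (R)-but-3-ene-1,2-diol; 2 methacryloyl chloride
Product: 4 (R)-1-(triethylsilyloxy)but-3-en-2-yl methacrylate, via primary silyl ether 3 (not isolated)
Conditions: TESCl (1.0 equiv), Et3N, DMAP (cat.), CH2Cl2, −78 → 0 °C; then 2, Et3N, 0 °C → rt
Reagents that add atoms: chlorotriethylsilane (TESCl), CC[Si](Cl)(CC)CC
Why: Selective silylation of the primary hydroxyl at low temperature followed by DMAP-catalysed acylation of the remaining allylic alcohol in the same flask gives the metathesis substrate; the C8 stereocentre is bought with 1 and is not touched.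

Step 2
Reactants: 4 (R)-1-(triethylsilyloxy)but-3-en-2-yl methacrylate
Product: 5 (R)-3-methyl-5-[(triethylsilyloxy)methyl]furan-2(5H)-one
Conditions: second-generation Grubbs catalyst (H2IMes)(PCy3)Cl2Ru=CHPh (5 mol%), toluene, 80 °C, argon sparge
Reagents that add atoms: none
Why: Ring-closing metathesis of the vinyl group onto the methacrylate closes the butenolide with loss of ethene and so fixes C9=C10 as the cis (in-ring) trisubstituted alkene needed for the next step.

Step 3
Reactants: 5 (R)-3-methyl-5-[(triethylsilyloxy)methyl]furan-2(5H)-one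
Product: 6 (3S,4S,5S)-3,4-dihydroxy-3-methyl-5-[(triethylsilyloxy)methyl]oxolan-2-one
Conditions: OsO4 (2 mol%), NMO (1.5 equiv), acetone/H2O 8:1, 0 °C → rt
Reagents that add atoms: osmium tetroxide (catalytic oxygen carrier), O=[Os](=O)(=O)=O; N-methylmorpholine N-oxide, C[N+]1([O-])CCOCC1; water, O
Why: Upjohn syn-dihydroxylation delivers both hydroxyls to the face of the butenolide opposite the C8 substituent, which sets C9 and C10 (2-C-methyl-L-ribonolactone pattern) by substrate control.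

Step 4
Reactants: 6 (3S,4S,5S)-3,4-dihydroxy-3-methyl-5-[(triethylsilyloxy)methyl]oxolan-2-one
Product: 8 (3S,4S,5S)-4-(TBS-oxy)-3-methyl-3-(TES-oxy)-5-[(TES-oxy)methyl]oxolan-2-one, via mono-TBS lactone 7 (not isolated)
Conditions: TBSOTf (1.05 equiv), 2,6-lutidine, CH2Cl2, −78 °C; then TESOTf (1.5 equiv), −78 → 0 °C
Reagents that add atoms: tert-butyldimethylsilyl triflate, CC(C)(C)[Si](C)(C)OS(=O)(=O)C(F)(F)F; triethylsilyl triflate, CC[Si](CC)(CC)OS(=O)(=O)C(F)(F)F
Why: Silyl triflate silylation discriminates by hindrance, so one equivalent of TBSOTf takes the secondary C9 hydroxyl (the group that must last to the end) and TESOTf then caps the tertiary C10 hydroxyl.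

Step 5
Reactants: 8 (3S,4S,5S)-4-(TBS-oxy)-3-methyl-3-(TES-oxy)-5-[(TES-oxy)methyl]oxolan-2-one
Product: 9 (3S,4S,5S)-4-(TBS-oxy)-3-methyl-3-(TES-oxy)-5-[(TES-oxy)methyl]oxolan-2-ol (lactol; both anomers)
Conditions: i-Bu2AlH (1.2 equiv), CH2Cl2, −78 °C; KNaC4H4O6 (aq)
Reagents that add atoms: none
Why: Low-temperature i-Bu2AlH reduction of the lactone stops at the aluminium lactolate and gives the lactol as a latent C1 aldehyde, so that C1 stays at the alcohol level (not a ketone within reach of C7) until after the macrocyclisation.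

Step 6
Reactants: 10 (R)-but-3-yn-2-ol
Product: 11 (R)-but-3-yn-2-yl methanesulfonate
Conditions: MsCl, Et3N, CH2Cl2, −78 → 0 °C
Reagents that add atoms: methanesulfonyl chloride, CS(=O)(=O)Cl
Why: O-Sulfonylation with retention at carbon gives the propargylic mesylate needed for the Marshall propargylation.

Step 7
Reactants: 11 (R)-but-3-yn-2-yl methanesulfonate; 12 2,2-dimethoxyacetaldehyde
Product: 13 (2S,3S)-1,1-dimethoxy-3-methylpent-4-yn-2-ol
Conditions: Pd(OAc)2 (5 mol%), PPh3 (5 mol%), Et2Zn (3 equiv), anhydrous 12, THF, −78 → −20 °C; NH4Cl (aq)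
Reagents that add atoms: none
Why: Marshall propargylation: zerovalent palladium (formed from Pd(OAc)2, PPh3 and Et2Zn) opens the mesylate anti to an allenylpalladium, transmetalation gives the allenylzinc, and its cyclic SE2' addition to the aldehyde gives the anti homopropargylic alcohol, with C4 set by chirality transfer from the mesylate and C5 by the anti transition state.

Step 8
Reactants: 13 (2S,3S)-1,1-dimethoxy-3-methylpent-4-yn-2-ol
Product: 14 tert-butyl{[(2S,3S)-1,1-dimethoxy-3-methylpent-4-yn-2-yl]oxy}dimethylsilane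
Conditions: TBSOTf, 2,6-lutidine, CH2Cl2, −78 → 0 °C
Reagents that add atoms: tert-butyldimethylsilyl triflate, CC(C)(C)[Si](C)(C)OS(=O)(=O)C(F)(F)F
Why: Standard silyl ether formation protects the C5 hydroxyl with a group that survives to the last step.

Step 9
Reactants: 14 tert-butyl{[(2S,3S)-1,1-dimethoxy-3-methylpent-4-yn-2-yl]oxy}dimethylsilane; 9 lactol (oxolan-2-ol from step 5)
Product: 16 (2S,3S,7R,8S,9S)-2,8-bis(TBS-oxy)-1,1-dimethoxy-3,7-dimethyl-6,7,9,10-tetrakis(TES-oxy)dec-4-yne (C1 epimers), via chain diol 15 (not isolated)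
Conditions: 14 (1.5 equiv), EtMgBr, THF, 0 → 40 °C; 9 (pre-treated with EtMgBr, 1.0 equiv), 0 °C → rt; then TESOTf (2.5 equiv), −78 → 0 °C; NaHCO3 (aq)
Reagents that add atoms: triethylsilyl triflate, CC[Si](CC)(CC)OS(=O)(=O)C(F)(F)F
Why: Grignard addition of the alkynylmagnesium bromide to the open hydroxy-aldehyde form of the lactol joins the two halves at C1–C2 and the two magnesium alkoxides (O1 and O8) are silylated in the same flask; both C1 epimers are carried on because C1 becomes a ketone in step 16.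

Step 10
Reactants: 16 tetrakis-TES chain (product of step 9)
Product: 17 (2R,3S,4R,8S,9S)-3,9-bis(TBS-oxy)-10,10-dimethoxy-4,8-dimethyl-2,4,5-tris(TES-oxy)dec-6-ynal (C7 aldehyde; C1 epimers)
Conditions: (COCl)2, DMSO, CH2Cl2, −78 → −40 °C; then Et3N, −78 → 0 °C
Reagents that add atoms: none
Why: Swern conditions oxidise a primary triethylsilyl ether directly to the aldehyde (activated DMSO attacks the unhindered ether oxygen and chloride removes silicon) while the secondary and tertiary silyl ethers, the acetal and the alkyne are untouched.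

Step 11
Reactants: 17 C7 aldehyde (product of step 10); 18 methyl acrylate
Product: 19 Baylis–Hillman adduct with C7(OH)–C11(=CH2)CO2Me (C1 and C7 epimers)
Conditions: 18 (neat, 15 equiv), DABCO (1.0 equiv), rt, 3–5 d
Reagents that add atoms: none
Why: Morita–Baylis–Hillman reaction of the α-silyloxy aldehyde with methyl acrylate installs C11–C13 on C7; the new carbinol centre is formed as a mixture and is erased in step 12.

Step 12
Reactants: 19 Baylis–Hillman adduct (product of step 11)
Product: 20 methyl (2Z)-2-(bromomethyl)enoate with C7H=C11(CH2Br)CO2Me (C1 epimers)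
Conditions: NBS, Me2S, CH2Cl2, 0 °C → rt
Reagents that add atoms: N-bromosuccinimide, O=C1CCC(=O)N1Br
Why: Corey–Kim-type bromination of the Baylis–Hillman alcohol proceeds with allylic transposition (SN2') to the thermodynamically preferred (Z)-2-(bromomethyl)enoate, which removes the C7 stereocentre.

Step 13
Reactants: 20 allylic bromide (product of step 12)
Product: 21 C6 aldehyde of the allylic bromide (C1 epimers)
Conditions: TESOTf (2 equiv), 2,4,6-collidine (3 equiv), CH2Cl2, 0 °C; then H2O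
Reagents that add atoms: water, O
Why: Fujioka acetal cleavage: TESOTf and collidine turn the dimethyl acetal into a collidinium N,O-acetal that water hydrolyses to the aldehyde under conditions that leave silyl ethers, the allylic bromide and the ester intact.

Step 14
Reactants: 21 bromo aldehyde (product of step 13)
Product: 23 (4S,5S,6S,7S,8S,9S,10R)-5,9-bis(TBS-oxy)-1,8,10-tris(TES-oxy)germacr-11(13)-en-2-yn-12,6-olide (C1 epimers), via hydroxy ester 22 (not isolated)
Conditions: CrCl2 (8 equiv), THF, rt, syringe-pump addition of 21 over 10 h (0.002 M final); NH4Cl (aq)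
Reagents that add atoms: none
Why: Intramolecular Nozaki–Hiyama–Kishi allylation under high dilution forms the C6–C7 bond (the bond made in the germacrene-forming cyclisation) through a chair transition state of the E-allylchromium, which gives the 6,7-anti relationship and, once the chromium alkoxide acylates on the C12 ester, the trans-fused α-methylene lactone; the 6S,7S facial sense relies on macrocyclic control with the C5 and C8 silyloxy groups pseudo-equatorial, and with C1 held as a silyl ether no other carbonyl is within reach of C7.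

Step 15
Reactants: 23 macrolactone (product of step 14)
Product: 24 (4S,5S,6S,7R,8S,9S,10R)-5,9-bis(TBS-oxy)-1,8,10-trihydroxygermacr-11(13)-en-2-yn-12,6-olide (C1 epimers)
Conditions: HF·pyridine, pyridine, THF, 0 °C → rt
Reagents that add atoms: none
Why: Buffered HF·pyridine cleaves the three triethylsilyl ethers (O1, O8, O10) much faster than the two hindered secondary TBS ethers (selective desilylation).

Step 16
Reactants: 24 triol (product of step 15)
Product: 26 (4R,5S,6S,7R,8S,9S,10S)-5,9-bis(TBS-oxy)-8-hydroxy-1-oxo-3,10-epoxygermacra-2,11(13)-dien-12,6-olide, via ynone 25 (not isolated)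
Conditions: MnO2 (activated, 20 equiv), CH2Cl2, rt; then Ph3PAuNTf2 (5 mol%), rt
Reagents that add atoms: none
Why: MnO2 oxidises only the propargylic C1 alcohol, and the resulting strained ten-membered 1-oxo-2-yne (a dehydrated 1,3-dione) is closed by gold-catalysed transannular 5-endo-dig addition of the tertiary C10 hydroxyl to C3 (oxa-Michael-type cycloisomerisation) to give the 3(2H)-furanone, with the C9 TBS ether blocking the six-membered alternative; no stereocentre changes.

Step 17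
Reactants: 26 furanone alcohol (product of step 16); 27 tigloyl chloride ((E)-2-methylbut-2-enoyl chloride)
Product: 28 (4R,5S,6S,7S,8S,9S,10S)-5,9-bis(TBS-oxy)-1-oxo-8-tigloyloxy-3,10-epoxygermacra-2,11(13)-dien-12,6-olide
Conditions: 27 (1.5 equiv), pyridine, DMAP (cat.), CH2Cl2, 0 °C → rt
Reagents that add atoms: none
Why: DMAP-catalysed acylation of the only free hydroxyl (secondary C8–OH) installs the tiglate with its E geometry intact.

Step 18
Reactants: 28 tiglate (product of step 17)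
Product: 29 (11R)-11,13-epoxide of 28
Conditions: t-BuOOH (5.5 M in decane), DBU, CH2Cl2, 0 °C
Reagents that add atoms: tert-butyl hydroperoxide, CC(C)(C)OO
Why: Weitz–Scheffer nucleophilic epoxidation: the tert-butyl peroxide anion adds to the exocyclic methylene of the lactone (far more electrophilic and less hindered than the tiglate or the vinylogous ester) and the lactone enolate closes onto oxygen from the α face (syn to H7, away from the C8 side of the ring), setting C11.

Step 19
Reactants: 29 spiro-epoxide (product of step 18)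
Product: 31 target CNP0340393.1, via chlorohydrin 30 (not isolated)
Conditions: HCl (4 M in dioxane, 3 equiv), CH2Cl2, 0 °C; then HF (48% aq.), MeCN, 0 °C → rt
Reagents that add atoms: hydrogen chloride, Cl
Why: Acid-promoted SN2 opening of the glycidic-type epoxide by chloride at the primary C13 gives the chlorohydrin with retention at C11, and HF in acetonitrile then removes both TBS ethers (desilylation).

## Compound list

1 | (R)-but-3-ene-1,2-diol | C=C[C@@H](O)CO | starting material
2 | methacryloyl chloride (2-methylprop-2-enoyl chloride) | C=C(C)C(Cl)=O | starting material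
3 | (R)-1-(triethylsilyloxy)but-3-en-2-ol | C=C[C@@H](O)CO[Si](CC)(CC)CC | intermediate
4 | (R)-1-(triethylsilyloxy)but-3-en-2-yl 2-methylprop-2-enoate | C=C[C@@H](OC(=O)C(C)=C)CO[Si](CC)(CC)CC | intermediate
5 | (R)-3-methyl-5-[(triethylsilyloxy)methyl]furan-2(5H)-one | O=C1O[C@@H](CO[Si](CC)(CC)CC)C=C1C | intermediate
6 | (3S,4S,5S)-3,4-dihydroxy-3-methyl-5-[(triethylsilyloxy)methyl]oxolan-2-one (5-O-TES-2-C-methyl-L-ribono-1,4-lactone) | O=C1O[C@@H](CO[Si](CC)(CC)CC)[C@H](O)[C@]1(C)O | intermediate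
7 | (3S,4S,5S)-4-(tert-butyldimethylsilyloxy)-3-hydroxy-3-methyl-5-[(triethylsilyloxy)methyl]oxolan-2-one | O=C1O[C@@H](CO[Si](CC)(CC)CC)[C@H](O[Si](C)(C)C(C)(C)C)[C@]1(C)O | intermediate
8 | (3S,4S,5S)-4-(tert-butyldimethylsilyloxy)-3-methyl-3-(triethylsilyloxy)-5-[(triethylsilyloxy)methyl]oxolan-2-one | O=C1O[C@@H](CO[Si](CC)(CC)CC)[C@H](O[Si](C)(C)C(C)(C)C)[C@]1(C)O[Si](CC)(CC)CC | intermediate
9 | (3S,4S,5S)-4-(tert-butyldimethylsilyloxy)-3-methyl-3-(triethylsilyloxy)-5-[(triethylsilyloxy)methyl]oxolan-2-ol (lactol, both anomers) | OC1O[C@@H](CO[Si](CC)(CC)CC)[C@H](O[Si](C)(C)C(C)(C)C)[C@]1(C)O[Si](CC)(CC)CC | intermediate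
10 | (R)-but-3-yn-2-ol | C#C[C@@H](C)O | starting material
11 | (R)-but-3-yn-2-yl methanesulfonate | C#C[C@@H](C)OS(C)(=O)=O | intermediate
12 | 2,2-dimethoxyacetaldehyde | COC(OC)C=O | starting material
13 | (2S,3S)-1,1-dimethoxy-3-methylpent-4-yn-2-ol | C#C[C@H](C)[C@H](O)C(OC)OC | intermediate
14 | tert-butyl{[(2S,3S)-1,1-dimethoxy-3-methylpent-4-yn-2-yl]oxy}dimethylsilane | C#C[C@H](C)[C@H](O[Si](C)(C)C(C)(C)C)C(OC)OC | intermediate
15 | (2S,3S,7R,8S,9S)-2,8-bis(tert-butyldimethylsilyloxy)-1,1-dimethoxy-3,7-dimethyl-7,10-bis(triethylsilyloxy)dec-4-yne-6,9-diol (epimers at position 6 = germacrane C1) | COC(OC)[C@@H](O[Si](C)(C)C(C)(C)C)[C@@H](C)C#CC(O)[C@@](C)(O[Si](CC)(CC)CC)[C@@H](O[Si](C)(C)C(C)(C)C)[C@@H](O)CO[Si](CC)(CC)CC | intermediate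
16 | (2S,3S,7R,8S,9S)-2,8-bis(tert-butyldimethylsilyloxy)-1,1-dimethoxy-3,7-dimethyl-6,7,9,10-tetrakis(triethylsilyloxy)dec-4-yne (epimers at position 6 = germacrane C1) | COC(OC)[C@@H](O[Si](C)(C)C(C)(C)C)[C@@H](C)C#CC(O[Si](CC)(CC)CC)[C@@](C)(O[Si](CC)(CC)CC)[C@@H](O[Si](C)(C)C(C)(C)C)[C@@H](O[Si](CC)(CC)CC)CO[Si](CC)(CC)CC | intermediate
17 | (2R,3S,4R,8S,9S)-3,9-bis(tert-butyldimethylsilyloxy)-10,10-dimethoxy-4,8-dimethyl-2,4,5-tris(triethylsilyloxy)dec-6-ynal (epimers at position 5 = germacrane C1) | COC(OC)[C@@H](O[Si](C)(C)C(C)(C)C)[C@@H](C)C#CC(O[Si](CC)(CC)CC)[C@@](C)(O[Si](CC)(CC)CC)[C@@H](O[Si](C)(C)C(C)(C)C)[C@@H](O[Si](CC)(CC)CC)C=O | intermediate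
18 | methyl acrylate | C=CC(=O)OC | starting material
19 | methyl (4S,5S,6R,10S,11S)-5,11-bis(tert-butyldimethylsilyloxy)-3-hydroxy-12,12-dimethoxy-6,10-dimethyl-2-methylidene-4,6,7-tris(triethylsilyloxy)dodec-8-ynoate (epimers at positions 3 and 7 = germacrane C7 and C1) | COC(OC)[C@@H](O[Si](C)(C)C(C)(C)C)[C@@H](C)C#CC(O[Si](CC)(CC)CC)[C@@](C)(O[Si](CC)(CC)CC)[C@@H](O[Si](C)(C)C(C)(C)C)[C@@H](O[Si](CC)(CC)CC)C(O)C(=C)C(=O)OC | intermediate
20 | methyl (2Z,4S,5S,6R,10S,11S)-2-(bromomethyl)-5,11-bis(tert-butyldimethylsilyloxy)-12,12-dimethoxy-6,10-dimethyl-4,6,7-tris(triethylsilyloxy)dodec-2-en-8-ynoate (epimers at position 7 = germacrane C1) | COC(OC)[C@@H](O[Si](C)(C)C(C)(C)C)[C@@H](C)C#CC(O[Si](CC)(CC)CC)[C@@](C)(O[Si](CC)(CC)CC)[C@@H](O[Si](C)(C)C(C)(C)C)[C@@H](O[Si](CC)(CC)CC)/C=C(\CBr)C(=O)OC | intermediate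
21 | methyl (2Z,4S,5S,6R,10S,11S)-2-(bromomethyl)-5,11-bis(tert-butyldimethylsilyloxy)-6,10-dimethyl-12-oxo-4,6,7-tris(triethylsilyloxy)dodec-2-en-8-ynoate (epimers at position 7 = germacrane C1) | O=C[C@@H](O[Si](C)(C)C(C)(C)C)[C@@H](C)C#CC(O[Si](CC)(CC)CC)[C@@](C)(O[Si](CC)(CC)CC)[C@@H](O[Si](C)(C)C(C)(C)C)[C@@H](O[Si](CC)(CC)CC)/C=C(\CBr)C(=O)OC | intermediate
22 | methyl (4S,5S,6S,7S,8S,9S,10R)-5,9-bis(tert-butyldimethylsilyloxy)-6-hydroxy-1,8,10-tris(triethylsilyloxy)germacr-11(13)-en-2-yn-12-oate (C1 epimers; formed as its chromium alkoxide) | CC[Si](CC)(CC)O[C@H]1[C@@H](C(=C)C(=O)OC)[C@H](O)[C@@H](O[Si](C)(C)C(C)(C)C)[C@@H](C)C#CC(O[Si](CC)(CC)CC)[C@@](C)(O[Si](CC)(CC)CC)[C@H]1O[Si](C)(C)C(C)(C)C | intermediate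
23 | (4S,5S,6S,7S,8S,9S,10R)-5,9-bis(tert-butyldimethylsilyloxy)-1,8,10-tris(triethylsilyloxy)germacr-11(13)-en-2-yn-12,6-olide (C1 epimers) | CC[Si](CC)(CC)O[C@H]1[C@@H]2[C@H](OC(=O)C2=C)[C@@H](O[Si](C)(C)C(C)(C)C)[C@@H](C)C#CC(O[Si](CC)(CC)CC)[C@@](C)(O[Si](CC)(CC)CC)[C@H]1O[Si](C)(C)C(C)(C)C | intermediate
24 | (4S,5S,6S,7R,8S,9S,10R)-5,9-bis(tert-butyldimethylsilyloxy)-1,8,10-trihydroxygermacr-11(13)-en-2-yn-12,6-olide (C1 epimers) | O[C@H]1[C@@H]2[C@H](OC(=O)C2=C)[C@@H](O[Si](C)(C)C(C)(C)C)[C@@H](C)C#CC(O)[C@@](C)(O)[C@H]1O[Si](C)(C)C(C)(C)C | intermediate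
25 | (4S,5S,6S,7R,8S,9S,10S)-5,9-bis(tert-butyldimethylsilyloxy)-8,10-dihydroxy-1-oxogermacr-11(13)-en-2-yn-12,6-olide | O[C@H]1[C@@H]2[C@H](OC(=O)C2=C)[C@@H](O[Si](C)(C)C(C)(C)C)[C@@H](C)C#CC(=O)[C@@](C)(O)[C@H]1O[Si](C)(C)C(C)(C)C | intermediate
26 | (4R,5S,6S,7R,8S,9S,10S)-5,9-bis(tert-butyldimethylsilyloxy)-8-hydroxy-1-oxo-3,10-epoxygermacra-2,11(13)-dien-12,6-olide | O[C@H]1[C@@H]2[C@H](OC(=O)C2=C)[C@@H](O[Si](C)(C)C(C)(C)C)[C@@H](C)C2=CC(=O)[C@@](C)(O2)[C@H]1O[Si](C)(C)C(C)(C)C | intermediate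
27 | tigloyl chloride ((E)-2-methylbut-2-enoyl chloride) | C/C=C(\C)C(Cl)=O | starting material
28 | (4R,5S,6S,7S,8S,9S,10S)-5,9-bis(tert-butyldimethylsilyloxy)-8-[(E)-2-methylbut-2-enoyloxy]-1-oxo-3,10-epoxygermacra-2,11(13)-dien-12,6-olide | C/C=C(\C)C(=O)O[C@H]1[C@@H]2[C@H](OC(=O)C2=C)[C@@H](O[Si](C)(C)C(C)(C)C)[C@@H](C)C2=CC(=O)[C@@](C)(O2)[C@H]1O[Si](C)(C)C(C)(C)C | intermediate
29 | (4R,5S,6S,7S,8S,9S,10S,11R)-5,9-bis(tert-butyldimethylsilyloxy)-11,13-epoxy-8-[(E)-2-methylbut-2-enoyloxy]-1-oxo-3,10-epoxygermacr-2-en-12,6-olide | C/C=C(\C)C(=O)O[C@H]1[C@@H]2[C@H](OC(=O)[C@]23CO3)[C@@H](O[Si](C)(C)C(C)(C)C)[C@@H](C)C2=CC(=O)[C@@](C)(O2)[C@H]1O[Si](C)(C)C(C)(C)C | intermediate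
30 | (4R,5S,6S,7S,8S,9S,10S,11S)-5,9-bis(tert-butyldimethylsilyloxy)-13-chloro-11-hydroxy-8-[(E)-2-methylbut-2-enoyloxy]-1-oxo-3,10-epoxygermacr-2-en-12,6-olide | C/C=C(\C)C(=O)O[C@H]1[C@@H]2[C@H](OC(=O)[C@]2(O)CCl)[C@@H](O[Si](C)(C)C(C)(C)C)[C@@H](C)C2=CC(=O)[C@@](C)(O2)[C@H]1O[Si](C)(C)C(C)(C)C | intermediate
31 | CNP0340393.1: (4R,5S,6S,7S,8S,9S,10S,11S)-13-chloro-5,9,11-trihydroxy-8-[(E)-2-methylbut-2-enoyloxy]-1-oxo-3,10-epoxygermacr-2-en-12,6-olide | C/C=C(\C)C(=O)O[C@H]1[C@@H]2[C@H](OC(=O)[C@]2(O)CCl)[C@@H](O)[C@@H](C)C2=CC(=O)[C@@](C)(O2)[C@H]1O | target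

## Step count and risks

Total step count: 19. Longest linear sequence: 16 steps (steps 1–5 and 9–19); the alkyne branch (steps 6–8) is 3 steps.

The three steps most likely to fail:

**Step 11 (Baylis–Hillman reaction).** The aldehyde 17 is hindered and carries a silyloxy group β to the carbonyl, so the amine-catalysed reaction may be slow or may eliminate. Fallback: setting out from 17, a Wittig reaction with methyl 2-(triphenylphosphoranylidene)propanoate (toluene, 60 °C) gives the (E)-2-methyl enoate F1. Wohl–Ziegler bromination of its ester-activated allylic methyl group (NBS, AIBN, PhCF3, 80 °C, solid K2CO3) then leads directly to bromide 20, where the route is rejoined. This replaces steps 11 and 12 and never passes through a carbinol at C7.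

**Step 14 (macrocyclisation).** The ring closure can lose to oligomerisation or to strain from the ring alkyne, and the C6/C7 facial sense rests on macrocyclic control alone; this is the least certain stereochemical point of the route. Fallback: setting out from 19, acetylation (Ac2O, pyridine, DMAP) gives the Baylis–Hillman acetate F2, and acetal cleavage as in step 13 gives the aldehyde acetate F3. The ring is then closed by a palladium/indium umpolung allylation (Pd(PPh3)4, InI, THF, high dilution): zerovalent palladium ionises the allylic acetate, indium monoiodide turns the π-allyl into an allylindium, and this adds to the C6 aldehyde and lactonises through 22, coming back at 23. No allylic halide has to be carried, and the different transition state gives a second chance at the C6/C7 facial sense.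

**Step 16 (oxidation and transannular furanone closure).** The ten-membered ynone 25 may be too labile, or the gold-catalysed 5-endo closure may be slow against the ring geometry. Fallback: setting out from 24 and passing through 25 as before, hydroiodination of the ynone (NaI, AcOH, MeCN, rt) gives the β-iodo enone F4. In F4 the alkyne strain is gone and C3 is already at the right oxidation level. Et3N (or Ag2CO3) then induces transannular addition–elimination of the C10 hydroxyl with loss of iodide, coming back at 26.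

Further compounds

F1 | step 11 | methyl (2E,4S,5S,6R,10S,11S)-5,11-bis(tert-butyldimethylsilyloxy)-12,12-dimethoxy-2,6,10-trimethyl-4,6,7-tris(triethylsilyloxy)dodec-2-en-8-ynoate (epimers at position 7) | COC(OC)[C@@H](O[Si](C)(C)C(C)(C)C)[C@@H](C)C#CC(O[Si](CC)(CC)CC)[C@@](C)(O[Si](CC)(CC)CC)[C@@H](O[Si](C)(C)C(C)(C)C)[C@@H](O[Si](CC)(CC)CC)/C=C(\C)C(=O)OC
F2 | step 14 | methyl (4S,5S,6R,10S,11S)-3-acetoxy-5,11-bis(tert-butyldimethylsilyloxy)-12,12-dimethoxy-6,10-dimethyl-2-methylidene-4,6,7-tris(triethylsilyloxy)dodec-8-ynoate (epimers at positions 3 and 7) | COC(OC)[C@@H](O[Si](C)(C)C(C)(C)C)[C@@H](C)C#CC(O[Si](CC)(CC)CC)[C@@](C)(O[Si](CC)(CC)CC)[C@@H](O[Si](C)(C)C(C)(C)C)[C@@H](O[Si](CC)(CC)CC)C(OC(C)=O)C(=C)C(=O)OC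
F3 | step 14 | methyl (4S,5S,6R,10S,11S)-3-acetoxy-5,11-bis(tert-butyldimethylsilyloxy)-6,10-dimethyl-2-methylidene-12-oxo-4,6,7-tris(triethylsilyloxy)dodec-8-ynoate (epimers at positions 3 and 7) | O=C[C@@H](O[Si](C)(C)C(C)(C)C)[C@@H](C)C#CC(O[Si](CC)(CC)CC)[C@@](C)(O[Si](CC)(CC)CC)[C@@H](O[Si](C)(C)C(C)(C)C)[C@@H](O[Si](CC)(CC)CC)C(OC(C)=O)C(=C)C(=O)OC
F4 | step 16 | (4R,5S,6S,7R,8S,9S,10S)-5,9-bis(tert-butyldimethylsilyloxy)-8,10-dihydroxy-3-iodo-1-oxogermacra-2,11(13)-dien-12,6-olide (C1 and C4 trans across C2=C3) | O[C@H]1[C@@H]2[C@H](OC(=O)C2=C)[C@@H](O[Si](C)(C)C(C)(C)C)[C@@H](C)/C(I)=C/C(=O)[C@@](C)(O)[C@H]1O[Si](C)(C)C(C)(C)C
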